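Drimane numbering (C-1 to C-11) is used for the decalin part. The target is the isofraxidin ether of a 9-epi-drima-1,7-dien-3-on-11-ol, and ring A is taken apart last: cutting C-1=C-2 and C-3–C-4 leaves a two-carbon ketene unit (C-2, C-3 and the ketone oxygen) and a ring-B aldehyde–alkene with CHO on C-10 and isopropenyl on C-5.
Enabling feature: in ring A the gem-dimethyl carbon C-4 and the enone carbon C-1 hang on the neighbouring ring-fusion atoms C-5 and C-10, so C-4 can arise as a tertiary radical from an isopropenyl group and C-1 as a non-enolisable aldehyde on quaternary C-10; only the CH–C(=O) pair C-2/C-3 of ring A is then missing.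
C-11–O: the preformed coumarin (commercial isofraxidin) is attached by Mitsunobu etherification before ring A exists, so that no free hydroxy enone is ever handled.
Ring B: (S)-carvone supplies C-5; C-10 is set by two α′-functionalisations anti to isopropenyl, C-9 by epoxidation, Wharton transposition and a suprafacial [2,3]-Wittig–Still shift that delivers C-11.
Ring order: ring B (chiral pool), coumarin rings attached intact, ring A closed last by the key annulation, which gives the target directly.

Key step: step 11

Remark: drimane numbers are used for the ring carbons of all intermediates, and α denotes the face opposite to the C-10 methyl group (the isopropenyl group on C-5 is β).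

Step 1
Reactants: 1 (S)-(+)-carvone
Product: 2 6-methylcarvone, (5S)-2,6-dimethyl-5-(prop-1-en-2-yl)cyclohex-2-en-1-one, both epimers at the new centre (future C-10)
Conditions: LiN(i-Pr)2, THF, −78 °C; MeI, −78 → 0 °C
Reagents that add atoms: iodomethane, CI
Why: Kinetic α′-deprotonation gives the cross-conjugated lithium dienolate and enolate alkylation installs the future C-10 methyl; the new centre need not be controlled because step 2 makes it planar again.

Step 2
Reactants: 2 6-methylcarvone
Product: 3 trimethylsilyl dienol ether of 2 (C-9 O-silyl, C-9=C-10 and C-7=C-8 double bonds)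
Conditions: LiN(i-Pr)2, THF, −78 → 0 °C; Me3SiCl, Et3N, −78 °C
Reagents that add atoms: chlorotrimethylsilane, C[Si](C)(C)Cl
Why: The remaining tertiary α′-hydrogen is removed under kinetic control and the enolate is trapped on oxygen (silyl enol ether formation), which fixes the nucleophilic site at C-10 for step 3.

Step 3
Reactants: 3 silyl dienol ether
Product: 4 keto acetal, (5R,6S)-6-(dimethoxymethyl)-2,6-dimethyl-5-(prop-1-en-2-yl)cyclohex-2-en-1-one
Conditions: HC(OMe)3, Me3SiOTf (0.1 equiv), CH2Cl2, −78 °C
Reagents that add atoms: trimethyl orthoformate, COC(OC)OC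
Why: Mukaiyama-type addition of the silyl enol ether to the dimethoxycarbenium ion formed from the orthoester creates quaternary C-10; the electrophile should enter anti to the neighbouring isopropenyl group, which places CH(OMe)2 (future C-1) α and the methyl β.

Step 4
Reactants: 4 keto acetal
Product: 5 7α,8α-epoxy ketone
Conditions: 30% aq. H2O2, NaOH (0.2 equiv), MeOH, 0 °C
Reagents that add atoms: hydrogen peroxide, OO
Why: Weitz–Scheffer nucleophilic epoxidation of the enone; hydroperoxide should add axially to C-7 on the face anti to the isopropenyl group and to the axial C-10 methyl, giving the α-epoxide.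

Step 5
Reactants: 5 epoxy ketone
Product: 6 allylic alcohol, (1S,4S,5R)-4-(dimethoxymethyl)-2,4-dimethyl-5-(prop-1-en-2-yl)cyclohex-2-en-1-ol (7α-OH, C-8=C-9)
Conditions: N2H4·H2O, AcOH (0.2 equiv), MeOH, 0 → 23 °C
Reagents that add atoms: none
Why: Wharton transposition: the epoxy hydrazone fragments with loss of N2 to the allylic alcohol, the C-7–O bond of the epoxide is kept (7α-OH) and the alkene moves to C-8=C-9.

Step 6
Reactants: 6 allylic alcohol
Product: 7 (tributylstannyl)methyl ether of 6
Conditions: KH, 18-crown-6, THF, 0 °C; Bu3SnCH2I, 23 °C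
Reagents that add atoms: tributyl(iodomethyl)stannane, CCCC[Sn](CCCC)(CCCC)CI
Why: Williamson etherification of the potassium alkoxide with the primary iodide; no stereocentre is touched.

Step 7
Reactants: 7 stannylmethyl ether
Product: 8 homoallylic alcohol, [(1S,5R,6R)-6-(dimethoxymethyl)-2,6-dimethyl-5-(prop-1-en-2-yl)cyclohex-2-en-1-yl]methanol (C-11 α on C-9, C-7=C-8)
Conditions: n-BuLi, THF, −78 °C; then H2O
Reagents that add atoms: none
Why: Tin–lithium exchange gives the α-alkoxymethyl lithium, which undergoes [2,3]-Wittig–Still rearrangement; the shift is suprafacial, so C-11 is delivered to C-9 on the face of the 7α C–O bond (trans to the C-10 methyl) while the alkene returns to C-7=C-8.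

Step 8
Reactants: 8 homoallylic alcohol; 9 isofraxidin (7-hydroxy-6,8-dimethoxycoumarin)
Product: 10 aryl ether acetal (isofraxidin O-7 bound to C-11)
Conditions: PPh3, DIAD, THF, 0 → 40 °C
Reagents that add atoms: none
Why: Mitsunobu etherification of the primary alcohol with the acidic phenol; the reacting carbon C-11 is not a stereocentre, and the coumarin lactone, the acetal and both alkenes are inert.

Step 9
Reactants: 10 aryl ether acetal
Product: 11 aldehyde, (1R,2S,6R)-2-{[(6,8-dimethoxy-2-oxo-2H-chromen-7-yl)oxy]methyl}-1,3-dimethyl-6-(prop-1-en-2-yl)cyclohex-3-ene-1-carbaldehyde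
Conditions: PPTS, acetone/H2O (4:1), 45 °C
Reagents that add atoms: water, O
Why: Acid-catalysed acetal hydrolysis frees the aldehyde on quaternary C-10, which cannot epimerise; the mild acid is chosen to avoid carbonyl-ene closure onto the isopropenyl group.

Step 10
Reactants: 12 ethoxyacetylene
Product: 14 (trimethylsilyl)ketene, via silyl ynol ether 13 (not isolated)
Conditions: n-BuLi, Et2O, −78 → 0 °C; Me3SiCl; filter, concentrate, then neat, 120 °C, distil
Reagents that add atoms: chlorotrimethylsilane, C[Si](C)(C)Cl
Why: C-Silylation of the lithium acetylide followed by thermal retro-ene loss of ethene from the 1-ethoxyalkyne, the standard route to silylketenes.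

Step 11
Reactants: 11 aldehyde; 14 (trimethylsilyl)ketene
Product: 16 target CNP0330704.1, via silyl aldol adduct 15 (not isolated)
Conditions: 14 (3 equiv), Fe(acac)3 (0.3 equiv), PhSiH2(Oi-Pr) (2 equiv), THF, 0 → 23 °C
Reagents that add atoms: none
Why: Proposed new method: hydrogen-atom transfer from an iron hydride (from Fe(acac)3 and the silane) to the 1,1-disubstituted isopropenyl alkene should give the tertiary C-4 radical, which adds to the sp carbonyl carbon of ketene 14 (C-3–C-4 bond); the α-silyl-α-keto radical is reduced by divalent iron to a ferric α-silyl enolate that adds to the neighbouring aldehyde (C-1–C-2 bond), and the β-oxido silane 15 loses Me3SiO− (Peterson olefination) to the enone while the silanolate regenerates the iron hydride with the silane. The closest known reaction type is the iron-hydride HAT-initiated radical–polar crossover annulation of γ,δ-unsaturated aldehydes with electron-poor alkenes (Giese addition, then aldol closure), joined here to two other known events, radical addition at the carbonyl carbon of ketenes and Peterson olefination of α-silyl ketone enolates with aldehydes. Ring A closes by a 6-(enolendo)-exo-trig aldol between two equatorial, trans-disposed arms on C-5 and C-10, so the trans ring fusion fixed earlier is carried over. No stereocentre is created: C-1 and C-2 end as the cis alkene that the six-membered ring enforces, and C-4 bears two identical methyl groups. The step needs HAT to the isopropenyl group in preference to the trisubstituted C-7=C-8 alkene and the coumarin C-3=C-4 bond, which the faster HAT to an unhindered, electron-rich 1,1-disubstituted alkene should secure, and it needs attack at the ketene carbonyl carbon, not at the silyl-bearing carbon, which the bulky silyl group and the stabilised α-keto radical formed should secure.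

Compound list
1 | (S)-(+)-carvone, (5S)-2-methyl-5-(prop-1-en-2-yl)cyclohex-2-en-1-one | CC1=CC[C@@H](CC1=O)C(C)=C | starting material
2 | (5S)-2,6-dimethyl-5-(prop-1-en-2-yl)cyclohex-2-en-1-one (6-methylcarvone, both C-6 epimers) | O=C1C(C)=CC[C@H](C(C)=C)C1C | intermediate
3 | trimethyl{[(3R)-2,6-dimethyl-3-(prop-1-en-2-yl)cyclohexa-1,5-dien-1-yl]oxy}silane | C[Si](C)(C)OC1=C(C)[C@@H](C(C)=C)CC=C1C | intermediate
4 | (5R,6S)-6-(dimethoxymethyl)-2,6-dimethyl-5-(prop-1-en-2-yl)cyclohex-2-en-1-one (CH(OMe)2 trans to isopropenyl) | O=C1C(C)=CC[C@H](C(C)=C)[C@@]1(C)C(OC)OC | intermediate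
5 | (1S,3S,4R,6S)-3-(dimethoxymethyl)-1,3-dimethyl-4-(prop-1-en-2-yl)-7-oxabicyclo[4.1.0]heptan-2-one (epoxide trans to isopropenyl) | O=C1[C@@]2(C)O[C@H]2C[C@H](C(C)=C)[C@@]1(C)C(OC)OC | intermediate
6 | (1S,4S,5R)-4-(dimethoxymethyl)-2,4-dimethyl-5-(prop-1-en-2-yl)cyclohex-2-en-1-ol | O[C@H]1C[C@H](C(C)=C)[C@@](C)(C(OC)OC)C=C1C | intermediate
7 | tributyl({[(1S,4S,5R)-4-(dimethoxymethyl)-2,4-dimethyl-5-(prop-1-en-2-yl)cyclohex-2-en-1-yl]oxy}methyl)stannane | CCCC[Sn](CCCC)(CCCC)CO[C@H]1C[C@H](C(C)=C)[C@@](C)(C(OC)OC)C=C1C | intermediate
8 | [(1S,5R,6R)-6-(dimethoxymethyl)-2,6-dimethyl-5-(prop-1-en-2-yl)cyclohex-2-en-1-yl]methanol | OC[C@H]1C(C)=CC[C@H](C(C)=C)[C@@]1(C)C(OC)OC | intermediate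
9 | isofraxidin, 7-hydroxy-6,8-dimethoxy-2H-chromen-2-one | COc1cc2ccc(=O)oc2c(OC)c1O | starting material
10 | 7-{[(1S,5R,6R)-6-(dimethoxymethyl)-2,6-dimethyl-5-(prop-1-en-2-yl)cyclohex-2-en-1-yl]methoxy}-6,8-dimethoxy-2H-chromen-2-one | COc1cc2ccc(=O)oc2c(OC)c1OC[C@H]1C(C)=CC[C@H](C(C)=C)[C@@]1(C)C(OC)OC | intermediate
11 | (1R,2S,6R)-2-{[(6,8-dimethoxy-2-oxo-2H-chromen-7-yl)oxy]methyl}-1,3-dimethyl-6-(prop-1-en-2-yl)cyclohex-3-ene-1-carbaldehyde | COc1cc2ccc(=O)oc2c(OC)c1OC[C@H]1C(C)=CC[C@H](C(C)=C)[C@@]1(C)C=O | intermediate
12 | ethoxyacetylene (ethoxyethyne) | CCOC#C | starting material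
13 | (ethoxyethynyl)trimethylsilane | CCOC#C[Si](C)(C)C | intermediate
14 | (trimethylsilyl)ketene, 2-(trimethylsilyl)ethen-1-one | C[Si](C)(C)C=C=O | intermediate
15 | silyl aldol adduct: 1-hydroxy-2-(trimethylsilyl)-1,2-dihydro derivative of 16, as its iron alkoxide (C-1 and C-2 not defined) | COc1cc2ccc(=O)oc2c(OC)c1OC[C@H]1C(C)=CC[C@@H]2C(C)(C)C(=O)C([Si](C)(C)C)C(O)[C@]21C | intermediate
16 | CNP0330704.1, 7-O-[(5S,9S,10R)-3-oxodrima-1,7-dien-11-yl]isofraxidin (trans ring fusion, C-11 trans to the C-10 methyl) | COc1cc2ccc(=O)oc2c(OC)c1OC[C@H]1C(C)=CC[C@@H]2C(C)(C)C(=O)C=C[C@]21C | target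

Total step count: 11. Longest linear sequence: 10 steps (steps 1 to 9 and 11, from (S)-carvone); step 10 is a one-step side branch.

Steps most likely to fail

Step 11 (the proposed new method). The tertiary radical may be reduced to the isopropyl group, or add at the silyl-bearing ketene carbon or at the coumarin double bond, before the C-3–C-4 bond forms; the enolate may also be protonated before ring A closes. The fallback uses known chemistry and sets out from aldehyde 11. A zinc-mediated Reformatsky-type addition of bromoacetonitrile (Zn, BrCH2CN, THF) to the aldehyde should form the C-1–C-2 bond and give the β-hydroxy nitrile F1. Iron-hydride hydrogen-atom transfer (Fe(acac)3, PhSiH3, EtOH, 60 °C) should then let the tertiary C-4 radical attack the nitrile carbon in a 6-exo-dig closure (C-3–C-4 bond), a known HAT-initiated nitrile cyclisation; dilute acid on work-up hydrolyses the ketimine to the β-hydroxy ketone F2. Acid-catalysed dehydration (p-TsOH, toluene, 80 °C) comes back to the route at the target 16.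

Step 5. Hydrazone formation at the ketone beside quaternary C-10 may be slow, and hydrazine may instead open the epoxide. The fallback sets out from epoxy ketone 5. Reduction (NaBH4, MeOH, 0 °C) should give the epoxy alcohol F3, which is converted (PhOC(S)Cl, pyridine, DMAP, CH2Cl2) into the O-phenyl thionocarbonate F4. Radical deoxygenation of the Barton–McCombie type (Bu3SnH, AIBN, toluene, 100 °C) generates the C-9 radical, which opens the neighbouring epoxide to the C-8=C-9 alkene and the 7α-oxygen radical; hydrogen transfer then comes back to the route at allylic alcohol 6.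

Step 8. Displacement at the β-branched C-11 beside quaternary C-10 by a phenol flanked by two methoxy groups may be slow, so the activated alcohol may be diverted into elimination or alkylation of the hydrazide. The fallback sets out from alcohol 8. Sulfonylation (Tf2O, 2,6-lutidine, CH2Cl2, −78 °C) should give the triflate F5, which is displaced by the potassium phenoxide of 9 (K2CO3, 18-crown-6, MeCN, 0 → 23 °C) in an SN2 reaction, coming back to the route at aryl ether 10.

Further compounds
F1 | step 11 | β-hydroxy nitrile from 11 (cyanomethyl carbinol at C-1, both epimers) | COc1cc2ccc(=O)oc2c(OC)c1OC[C@H]1C(C)=CC[C@H](C(C)=C)[C@@]1(C)C(O)CC#N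
F2 | step 11 | β-hydroxy ketone, 1-hydroxy-1,2-dihydro derivative of 16 | COc1cc2ccc(=O)oc2c(OC)c1OC[C@H]1C(C)=CC[C@@H]2C(C)(C)C(=O)CC(O)[C@]21C
F3 | step 5 | epoxy alcohol from 5 (C-9 carbinol, either epimer) | OC1[C@@]2(C)O[C@H]2C[C@H](C(C)=C)[C@@]1(C)C(OC)OC
F4 | step 5 | O-phenyl thionocarbonate of F3 | S=C(Oc1ccccc1)OC1[C@@]2(C)O[C@H]2C[C@H](C(C)=C)[C@@]1(C)C(OC)OC
F5 | step 8 | trifluoromethanesulfonate of 8 | O=S(=O)(OC[C@H]1C(C)=CC[C@H](C(C)=C)[C@@]1(C)C(OC)OC)C(F)(F)F
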